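**Retrosynthetic overview**

1. Ring numbering: C1 ketone, C2 (acetate arm), C3 (vinylic CH), C4 (carbinol), C5 (geranylgeranyl), C6 (CH2). The strategy rests on the γ-hydroxy enone of the cyclohexenone ring: C4 is bonded to C3, the β-carbon of the C1 enone, so C3–C4 is cut into a β-acylvinyl nucleophile (C3) and an aldehyde (C4).
2. The only carbocycle is closed last, by an intramolecular Nozaki–Hiyama–Kishi reaction of the (Z)-β-iodoenone aldehyde 23, which gives the target 25 directly.
3. 23 comes from keto ester 21 (desilylation, oxidation of C4). The acetate arm is grown from a vinyl group (hydroboration, two oxidations, methylation), and the (Z)-iodoalkene comes from alkoxide-directed anti-vinylmagnesiation and iodination of the C1 ethynyl carbinol 13.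
4. 13 comes from lactol 10 and ethynylmagnesium bromide. Lactone 9 comes from the Evans alkylation of N-succinoyl oxazolidinone 5 with geranylgeranyl bromide 2, which sets C5.

Key step: step 15

Remark: "geranylgeranyl" means (2E,6E,10E)-3,7,11,15-tetramethylhexadeca-2,6,10,14-tetraen-1-yl; the C1 carbinol of 12, 13 and 16–18 is carried as both epimers, which is harmless because step 10 oxidises C1 to the ketone.

**Route**

Step 1
Reactants: 1 (2E,6E,10E)-geranylgeraniol
Product: 2 (2E,6E,10E)-geranylgeranyl bromide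
Conditions: PBr3 (0.4 equiv), Et2O, −10 to 0 °C; used crude
Reagents that add atoms: phosphorus tribromide, BrP(Br)Br
Why: Conversion of a primary allylic alcohol into the allylic bromide with PBr3 (SN2 on the phosphite ester) is the standard entry to polyprenyl bromides and at low temperature leaves the four trisubstituted alkenes untouched.

Step 2
Reactants: 3 (R)-4-benzyl-2-oxazolidinone; 4 methyl 4-chloro-4-oxobutanoate
Product: 5 methyl 4-[(4R)-4-benzyl-2-oxo-1,3-oxazolidin-3-yl]-4-oxobutanoate
Conditions: Et3N, DMAP (cat.), CH2Cl2, 0 °C to rt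
Reagents that add atoms: none
Why: N-Acylation of the oxazolidinone by the acid chloride under amine base with nucleophilic catalysis gives the imide, since the acyl chloride is far more electrophilic than the methyl ester.

Step 3
Reactants: 5 methyl 4-[(4R)-4-benzyl-2-oxo-1,3-oxazolidin-3-yl]-4-oxobutanoate; 2 geranylgeranyl bromide
Product: 7 methyl (3R,5E,9E,13E)-3-[(4R)-4-benzyl-2-oxo-1,3-oxazolidine-3-carbonyl]-6,10,14,18-tetramethylnonadeca-5,9,13,17-tetraenoate, via sodium enolate 6 (not isolated)
Conditions: NaN(SiMe3)2, THF, −78 °C; then 2, −78 to −40 °C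
Reagents that add atoms: none
Why: Evans asymmetric alkylation, in which the base removes the more acidic imide α-proton rather than the ester α-proton to give the chelated Z-enolate 6, and the allylic bromide reacts at its primary carbon on the face opposite the benzyl group of the (R)-auxiliary, which sets C5 as R.

Step 4
Reactants: 7 alkylated imide
Product: 9 (4R)-4-geranylgeranyloxolan-2-one, via hydroxy ester 8 (not isolated)
Conditions: NaBH4, THF/H2O, 0 °C to rt; then PPTS (cat.), CH2Cl2, rt
Reagents that add atoms: none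
Why: Reductive cleavage of the auxiliary followed by lactonisation, in which borohydride reduces the activated exocyclic imide carbonyl to the primary alcohol and spares the methyl ester, and the γ-hydroxy ester 8 then closes to the five-membered lactone with C5 untouched.

Step 5
Reactants: 9 (4R)-4-geranylgeranyloxolan-2-one
Product: 10 (4R)-4-geranylgeranyloxolan-2-ol (lactol, both anomers)
Conditions: i-Bu2AlH (1.1 equiv), CH2Cl2, −78 °C; aq. KNaC4H4O6
Reagents that add atoms: none
Why: Partial reduction of a γ-lactone with i-Bu2AlH stops at the lactol because the tetrahedral aluminium hemiacetal is stable at −78 °C.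

Step 6
Reactants: 10 lactol; 11 ethynylmagnesium bromide
Product: 12 (2R)-2-geranylgeranylhex-5-yne-1,4-diol (both C4 epimers)
Conditions: HC≡CMgBr (3.5 equiv), THF, 0 °C to rt; aq. NH4Cl
Reagents that add atoms: none
Why: Grignard addition to the open hydroxy-aldehyde form of the lactol, in which the first equivalent deprotonates and the second adds to the aldehyde, gives the propargylic carbinol that becomes C1.

Step 7
Reactants: 12 (2R)-2-geranylgeranylhex-5-yne-1,4-diol
Product: 13 (5R)-6-[(tert-butyldimethylsilyl)oxy]-5-geranylgeranylhex-1-yn-3-ol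
Conditions: TBSCl (1.05 equiv), imidazole, CH2Cl2, 0 °C
Reagents that add atoms: tert-butyldimethylsilyl chloride, CC(C)(C)[Si](C)(C)Cl
Why: Silylation with TBSCl and imidazole is selective for the unhindered primary hydroxyl over the secondary propargylic one, which stays free to direct step 8.

Step 8
Reactants: 13 mono-silyl ether; 14 vinylmagnesium chloride
Product: 16 (1Z,5R)-6-[(tert-butyldimethylsilyl)oxy]-2-ethenyl-5-geranylgeranyl-1-iodohex-1-en-3-ol, via magnesium chelate 15 (not isolated)
Conditions: CH2=CHMgCl (4 equiv), CuI (15 mol%), THF, −20 °C to rt; then I2, −78 to 0 °C; aq. Na2S2O3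
Reagents that add atoms: iodine, II
Why: Copper-catalysed, alkoxide-directed anti-carbomagnesiation of a propargylic alcohol delivers the vinyl group to C2 and leaves magnesium on C3 inside the five-membered chelate 15, so iodinolysis with retention places iodine on C3 cis to C1 (Z), the geometry that the ring closure needs.

Step 9
Reactants: 16 iododiene alcohol
Product: 18 (3Z,6R)-7-[(tert-butyldimethylsilyl)oxy]-6-geranylgeranyl-3-(iodomethylidene)heptane-1,4-diol, via alkylborane 17 (not isolated)
Conditions: 9-BBN (2.5 equiv), THF, 0 °C to rt; then H2O2, aq. NaOH, 0 °C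
Reagents that add atoms: hydrogen peroxide, OO
Why: Hydroboration–oxidation with the bulky 9-BBN is anti-Markovnikov and strongly selective for the monosubstituted vinyl group over the four trisubstituted alkenes and the deactivated iodoalkene, and alkaline peroxide replaces boron by hydroxyl without touching the alkenyl iodide.

Step 10
Reactants: 18 diol
Product: 19 (3Z,6R)-7-[(tert-butyldimethylsilyl)oxy]-6-geranylgeranyl-1-hydroxy-3-(iodomethylidene)heptan-4-one
Conditions: MnO2 (activated, excess), CH2Cl2, rt, dark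
Reagents that add atoms: none
Why: Allylic oxidation with MnO2 converts the C1 carbinol into the enone and leaves the saturated primary alcohol, and doing this first removes the hydroxyl that would otherwise form a lactol and lactone with the arm in the next oxidation.

Step 11
Reactants: 19 hydroxy enone
Product: 20 (3Z,6R)-7-[(tert-butyldimethylsilyl)oxy]-6-geranylgeranyl-3-(iodomethylidene)-4-oxoheptanoic acid
Conditions: TEMPO (20 mol%), PhI(OAc)2 (2.5 equiv), MeCN/H2O, rt
Reagents that add atoms: water, O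
Why: Oxoammonium-catalysed oxidation in aqueous acetonitrile takes the primary alcohol through the aldehyde hydrate to the carboxylic acid under near-neutral conditions that the polyene, the silyl ether and the iodoenone should tolerate.

Step 12
Reactants: 20 keto acid
Product: 21 methyl (3Z,6R)-7-[(tert-butyldimethylsilyl)oxy]-6-geranylgeranyl-3-(iodomethylidene)-4-oxoheptanoate
Conditions: Me3SiCHN2 (1.2 equiv), PhMe/MeOH, 0 °C; AcOH quench
Reagents that add atoms: (trimethylsilyl)diazomethane, C[Si](C)(C)C=[N+]=[N-]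
Why: O-Methylation of the carboxylic acid by the diazoalkane (protonation, then SN2 by the carboxylate) needs no base, so the β-iodoenone and the acidic arm methylene are not disturbed.

Step 13
Reactants: 21 silyl keto ester
Product: 22 methyl (3Z,6R)-6-geranylgeranyl-7-hydroxy-3-(iodomethylidene)-4-oxoheptanoate
Conditions: HF·pyridine, pyridine, THF, 0 °C to rt
Reagents that add atoms: none
Why: Fluoride-mediated cleavage of the primary silyl ether with pyridine-buffered HF·pyridine is mild enough for the iodoenone, the ester and the acid-sensitive polyene.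

Step 14
Reactants: 22 hydroxy ketone
Product: 23 methyl (3Z,6R)-6-geranylgeranyl-3-(iodomethylidene)-4,7-dioxoheptanoate
Conditions: Dess–Martin periodinane (1.3 equiv), NaHCO3, CH2Cl2, 0 °C to rt; used at once
Reagents that add atoms: none
Why: Dess–Martin oxidation of the primary alcohol under bicarbonate buffer gives the aldehyde without a base strong enough to epimerise the α-stereocentre C5 or to isomerise the iodoenone.

Step 15
Reactants: 23 (Z)-β-iodoenone aldehyde
Product: 25 target methyl 2-[(3R,4R)-4-geranylgeranyl-3-hydroxy-6-oxocyclohex-1-en-1-yl]acetate, via alkenylchromium 24 (not isolated)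
Conditions: CrCl2 (6 equiv), NiCl2 (2 mol%), degassed DMSO/THF, rt, 0.005 M; neutral aqueous work-up
Reagents that add atoms: none
Why: Intramolecular Nozaki–Hiyama–Kishi reaction: zerovalent nickel, formed from NiCl2 by CrCl2, inserts into the C3–I bond with retention, the alkenyl group passes to trivalent chromium to give 24, and this β-acylvinyl nucleophile adds to the C4 aldehyde; the closest precedents are chromium-mediated cyclisations of iodoalkene aldehydes and couplings of β-iodoenones and β-iodoacrylates with aldehydes. The cyclohexenone ring closes in 6-exo-trig mode (C3 onto the C4 carbonyl carbon, oxygen outside the ring), which only the Z-alkenyl metal can reach. The new C4 stereocentre is controlled by C5: in the half-chair transition state the geranylgeranyl chain sits pseudo-equatorial and anti to the forming C3–C4 bond, while the chromium-bound aldehyde oxygen stands pseudo-axial between C6 and the side chain (Felkin–Anh orientation), which should favour the 4,5-cis (4R,5R) carbinol. The step needs chemoselectivity for the aldehyde over the C1 ketone and the ester, which organochromium reagents provide, and retention of configuration at C5, which the non-basic medium and the immediate use of 23 should secure. High dilution suppresses intermolecular coupling and the low nickel loading limits homocoupling of the alkenyl iodide.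

**Compound list**

1 | (2E,6E,10E)-geranylgeraniol | OC/C=C(\C)CC/C=C(\C)CC/C=C(\C)CCC=C(C)C | starting material
2 | (2E,6E,10E)-geranylgeranyl bromide | BrC/C=C(\C)CC/C=C(\C)CC/C=C(\C)CCC=C(C)C | intermediate
3 | (R)-4-benzyl-2-oxazolidinone | O=C1OC[C@@H](Cc2ccccc2)N1 | starting material
4 | methyl 4-chloro-4-oxobutanoate | COC(=O)CCC(=O)Cl | starting material
5 | methyl 4-[(4R)-4-benzyl-2-oxo-1,3-oxazolidin-3-yl]-4-oxobutanoate | O=C1OC[C@@H](Cc2ccccc2)N1C(=O)CCC(=O)OC | intermediate
6 | sodium Z-enolate of 5 (not isolated) | O=C1OC[C@@H](Cc2ccccc2)N1/C([O-])=C/CC(=O)OC.[Na+] | intermediate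
7 | methyl (3R,5E,9E,13E)-3-[(4R)-4-benzyl-2-oxo-1,3-oxazolidine-3-carbonyl]-6,10,14,18-tetramethylnonadeca-5,9,13,17-tetraenoate | O=C1OC[C@@H](Cc2ccccc2)N1C(=O)[C@H](C/C=C(\C)CC/C=C(\C)CC/C=C(\C)CCC=C(C)C)CC(=O)OC | intermediate
8 | methyl (3R,5E,9E,13E)-3-(hydroxymethyl)-6,10,14,18-tetramethylnonadeca-5,9,13,17-tetraenoate (not isolated) | OC[C@H](C/C=C(\C)CC/C=C(\C)CC/C=C(\C)CCC=C(C)C)CC(=O)OC | intermediate
9 | (4R)-4-geranylgeranyloxolan-2-one | O1C[C@H](C/C=C(\C)CC/C=C(\C)CC/C=C(\C)CCC=C(C)C)CC1=O | intermediate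
10 | (4R)-4-geranylgeranyloxolan-2-ol (anomers) | O1C[C@H](C/C=C(\C)CC/C=C(\C)CC/C=C(\C)CCC=C(C)C)CC1O | intermediate
11 | ethynylmagnesium bromide | C#C[Mg]Br | starting material
12 | (2R)-2-geranylgeranylhex-5-yne-1,4-diol (C4 epimers) | OC[C@H](C/C=C(\C)CC/C=C(\C)CC/C=C(\C)CCC=C(C)C)CC(O)C#C | intermediate
13 | (5R)-6-[(tert-butyldimethylsilyl)oxy]-5-geranylgeranylhex-1-yn-3-ol | CC(C)(C)[Si](C)(C)OC[C@H](C/C=C(\C)CC/C=C(\C)CC/C=C(\C)CCC=C(C)C)CC(O)C#C | intermediate
14 | vinylmagnesium chloride | C=C[Mg]Cl | starting material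
15 | cyclic alkenylmagnesium alkoxide, a 2,5-dihydro-1,2-oxamagnesole with magnesium on C3 (not isolated) | CC(C)(C)[Si](C)(C)OC[C@H](C/C=C(\C)CC/C=C(\C)CC/C=C(\C)CCC=C(C)C)CC1O[Mg]C=C1C=C | intermediate
16 | (1Z,5R)-6-[(tert-butyldimethylsilyl)oxy]-2-ethenyl-5-geranylgeranyl-1-iodohex-1-en-3-ol | CC(C)(C)[Si](C)(C)OC[C@H](C/C=C(\C)CC/C=C(\C)CC/C=C(\C)CCC=C(C)C)CC(O)/C(C=C)=C\I | intermediate
17 | B-alkyl-9-borabicyclo[3.3.1]nonane adduct of 16 (not isolated) | CC(C)(C)[Si](C)(C)OC[C@H](C/C=C(\C)CC/C=C(\C)CC/C=C(\C)CCC=C(C)C)CC(O)/C(CCB1C2CCCC1CCC2)=C\I | intermediate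
18 | (3Z,6R)-7-[(tert-butyldimethylsilyl)oxy]-6-geranylgeranyl-3-(iodomethylidene)heptane-1,4-diol | CC(C)(C)[Si](C)(C)OC[C@H](C/C=C(\C)CC/C=C(\C)CC/C=C(\C)CCC=C(C)C)CC(O)/C(CCO)=C\I | intermediate
19 | (3Z,6R)-7-[(tert-butyldimethylsilyl)oxy]-6-geranylgeranyl-1-hydroxy-3-(iodomethylidene)heptan-4-one | CC(C)(C)[Si](C)(C)OC[C@H](C/C=C(\C)CC/C=C(\C)CC/C=C(\C)CCC=C(C)C)CC(=O)/C(CCO)=C\I | intermediate
20 | (3Z,6R)-7-[(tert-butyldimethylsilyl)oxy]-6-geranylgeranyl-3-(iodomethylidene)-4-oxoheptanoic acid | CC(C)(C)[Si](C)(C)OC[C@H](C/C=C(\C)CC/C=C(\C)CC/C=C(\C)CCC=C(C)C)CC(=O)/C(CC(=O)O)=C\I | intermediate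
21 | methyl (3Z,6R)-7-[(tert-butyldimethylsilyl)oxy]-6-geranylgeranyl-3-(iodomethylidene)-4-oxoheptanoate | CC(C)(C)[Si](C)(C)OC[C@H](C/C=C(\C)CC/C=C(\C)CC/C=C(\C)CCC=C(C)C)CC(=O)/C(CC(=O)OC)=C\I | intermediate
22 | methyl (3Z,6R)-6-geranylgeranyl-7-hydroxy-3-(iodomethylidene)-4-oxoheptanoate | OC[C@H](C/C=C(\C)CC/C=C(\C)CC/C=C(\C)CCC=C(C)C)CC(=O)/C(CC(=O)OC)=C\I | intermediate
23 | methyl (3Z,6R)-6-geranylgeranyl-3-(iodomethylidene)-4,7-dioxoheptanoate (key-step precursor) | O=C[C@H](C/C=C(\C)CC/C=C(\C)CC/C=C(\C)CCC=C(C)C)CC(=O)/C(CC(=O)OC)=C\I | intermediate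
24 | alkenylchromium dichloride of 23, trivalent chromium on C3 (not isolated) | O=C[C@H](C/C=C(\C)CC/C=C(\C)CC/C=C(\C)CCC=C(C)C)CC(=O)/C(CC(=O)OC)=C\[Cr](Cl)Cl | intermediate
25 | methyl 2-[(3R,4R)-4-geranylgeranyl-3-hydroxy-6-oxocyclohex-1-en-1-yl]acetate (CNP0274044.1) | COC(=O)CC1=C[C@H](O)[C@H](C/C=C(\C)CC/C=C(\C)CC/C=C(\C)CCC=C(C)C)CC1=O | target

**Step count**

Total: 15 steps. Longest linear sequence: 14 steps (steps 2–15 from 3 and 4, or step 1 followed by steps 3–15 from 1).

**Steps most likely to fail**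

1. Step 15. The aldehyde may be attacked on the other face, giving the 4,5-trans carbinol, and the γ-hydroxy enone may lose water towards the phenol if the work-up is not neutral. Fallback, setting out from 23 and returning at 25: the cyclisation is run as written and the methyl 2-[(3S,4R)-4-geranylgeranyl-3-hydroxy-6-oxocyclohex-1-en-1-yl]acetate F1 (4,5-trans epimer) is separated. Mitsunobu esterification (4-nitrobenzoic acid, PPh3, DIAD, THF, 0 °C) inverts C4 to the 4,5-cis 4-nitrobenzoate of the target carbinol F2. Mild methanolysis (K2CO3, MeOH, 0 °C) then gives 25.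

2. Step 8. Deprotonation of the terminal alkyne by the Grignard reagent may compete with carbometallation, so that addition stalls at the acetylide or iodine ends up on the alkyne terminus. Fallback, setting out from 10 and returning at 16: the alkyne is capped with silicon.
   - Lactol 10 is treated with Me3SiC≡CLi (THF, −78 to 0 °C) to give (2R)-2-geranylgeranyl-6-(trimethylsilyl)hex-5-yne-1,4-diol F3.
   - TBSCl and imidazole give (5R)-6-[(tert-butyldimethylsilyl)oxy]-5-geranylgeranyl-1-(trimethylsilyl)hex-1-yn-3-ol F4.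
   - Uncatalysed alkoxide-directed anti-vinylmagnesiation of this internal alkynol (CH2=CHMgCl, THF, reflux), with no acidic C–H and with silicon stabilising the C3 carbanion, followed by I2, gives (1Z,5R)-6-[(tert-butyldimethylsilyl)oxy]-2-ethenyl-5-geranylgeranyl-1-iodo-1-(trimethylsilyl)hex-1-en-3-ol F5.
   - Protodesilylation of the α-iodoalkenylsilane with retention (NaOMe, MeOH, rt) gives 16.

3. Step 11. The transient β,γ-unsaturated aldehyde may enolise and shift or scramble the C2=C3 double bond, or the arm hydroxyl of 19 may displace the C3 iodide by addition–elimination. Fallback, setting out from 18 and returning at 21: the C1 oxygen is tied up during the arm oxidation.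
   - TEMPO (cat.) and PhI(OAc)2 in CH2Cl2 convert the 1,4-diol 18 into (4Z)-5-[(2R)-3-[(tert-butyldimethylsilyl)oxy]-2-geranylgeranylpropyl]-4-(iodomethylidene)oxolan-2-one F6.
   - Saponification (LiOH, THF/H2O, 0 °C) and alkylation of the carboxylate (MeI, DMF) give methyl (3Z,6R)-7-[(tert-butyldimethylsilyl)oxy]-6-geranylgeranyl-4-hydroxy-3-(iodomethylidene)heptanoate F7.
   - F7 is oxidised at once with Dess–Martin periodinane (NaHCO3, CH2Cl2) to 21.

Further compounds
F1 | step 15 | methyl 2-[(3S,4R)-4-geranylgeranyl-3-hydroxy-6-oxocyclohex-1-en-1-yl]acetate (4,5-trans epimer) | COC(=O)CC1=C[C@@H](O)[C@H](C/C=C(\C)CC/C=C(\C)CC/C=C(\C)CCC=C(C)C)CC1=O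
F2 | step 15 | 4-nitrobenzoate of the target carbinol (4,5-cis, C4 R, C5 R) | COC(=O)CC1=C[C@H](OC(=O)c2ccc(cc2)[N+](=O)[O-])[C@H](C/C=C(\C)CC/C=C(\C)CC/C=C(\C)CCC=C(C)C)CC1=O
F3 | step 8 | (2R)-2-geranylgeranyl-6-(trimethylsilyl)hex-5-yne-1,4-diol | OC[C@H](C/C=C(\C)CC/C=C(\C)CC/C=C(\C)CCC=C(C)C)CC(O)C#C[Si](C)(C)C
F4 | step 8 | (5R)-6-[(tert-butyldimethylsilyl)oxy]-5-geranylgeranyl-1-(trimethylsilyl)hex-1-yn-3-ol | CC(C)(C)[Si](C)(C)OC[C@H](C/C=C(\C)CC/C=C(\C)CC/C=C(\C)CCC=C(C)C)CC(O)C#C[Si](C)(C)C
F5 | step 8 | (1Z,5R)-6-[(tert-butyldimethylsilyl)oxy]-2-ethenyl-5-geranylgeranyl-1-iodo-1-(trimethylsilyl)hex-1-en-3-ol | CC(C)(C)[Si](C)(C)OC[C@H](C/C=C(\C)CC/C=C(\C)CC/C=C(\C)CCC=C(C)C)CC(O)/C(C=C)=C(\I)[Si](C)(C)C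
F6 | step 11 | (4Z)-5-[(2R)-3-[(tert-butyldimethylsilyl)oxy]-2-geranylgeranylpropyl]-4-(iodomethylidene)oxolan-2-one | CC(C)(C)[Si](C)(C)OC[C@H](C/C=C(\C)CC/C=C(\C)CC/C=C(\C)CCC=C(C)C)CC1OC(=O)C/C1=C/I
F7 | step 11 | methyl (3Z,6R)-7-[(tert-butyldimethylsilyl)oxy]-6-geranylgeranyl-4-hydroxy-3-(iodomethylidene)heptanoate | CC(C)(C)[Si](C)(C)OC[C@H](C/C=C(\C)CC/C=C(\C)CC/C=C(\C)CCC=C(C)C)CC(O)/C(CC(=O)OC)=C\I
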